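**Strategy.** Ring A (C1'–C6') plus the cinnamoyl chain is treated as a folded tetraketide. Yangonin 1 already supplies C4' (lactone carbonyl C2), C5' (C3), C6' with its methoxy group (C4), C1' (C5) and, from C6 outward, the intact E-4-methoxycinnamoyl unit. Only C3' and C2' are missing. These come from tert-butyl acetate 2. Its lithium enolate 3 is acylated by the lactone (C3'–C4'), and the opened chain 4 refolds by Claisen closure (C1'–C2') to chalcone 5 in the same flask (one ring, two C–C bonds). Chromene annulation with 3-methylbut-2-enal 6 across C3' and O4', through quinone methide 7, then gives the target 8.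

Key step: step 1

Remark: primed locants refer to chalcone ring A and unprimed ones to the pyranone; 4 is drawn in its neutral keto form although it exists in the flask as a dilithium dianion; yangonin is taken as a catalogue kavalactone of E configuration.

Step 1
Reactants: 1 yangonin; 2 tert-butyl acetate
Product: 5 (E)-2',4'-dihydroxy-4,6'-dimethoxychalcone, via lithium enolate 3 (not isolated), via opened keto ester 4 (not isolated)
Conditions: LiN(iPr)2 (commercial solution, 3.0 equiv), 2 (3.3 equiv), THF, −78 °C; then 1 in THF, −78 → 0 °C; then 25–50 °C; AcOH, −20 °C
Reagents that add atoms: none
Why: Proposed new method: enolate 3 should add to C2 of 1, the only carbonyl carbon and an enol-ester acyl group whose leaving group is a conjugated enolate, so that collapse of the adduct cleaves C2–O1 and sets the C3'–C4' bond; a second equivalent of 3 deprotonates C3' of the new β-keto ester, which blocks the reverse reaction and leaves 4 as a dilithium dianion. In this dianion the former pyranone C5 (C1'), the α-carbon of the cinnamoyl enolate and the less stabilised of the two carbanion sites, attacks the tert-butyl ester in a 6-(enolexo)-exo-trig Claisen (Dieckmann-type) closure that forms C1'–C2' and ring A; tert-butoxide leaves and the cyclic triketone tautomerises to the bis-phenoxide of 5, so aromatisation makes the sequence irreversible. The closest known reaction types are the crossed Claisen acylation of excess lithio tert-butyl acetate by esters and lactones, the opening of 4-methoxy-2-pyranones at the lactone carbonyl by lithium carbanions, and the strong-base Claisen cyclisation of 3,5,7-triketo esters to acylphloroglucinols. Attack at C2 rather than at C4, C6 or the styryl terminus is required, and it should be secured by kinetic addition of a hard lithium ester enolate at −78 °C to a pyranone whose conjugate positions are all damped by donors (4-OMe, ring O1, the anisyl group), with the slight excess of 2 leaving no free LiN(iPr)2 to metalate C3 or C5. Claisen rather than aldol closure (C3' on the cinnamoyl carbonyl) is required, and it should be secured because that ketone is held as its enolate, because a lithium aldolate has no leaving group in aprotic base and can only revert whereas the Claisen adduct expels tert-butoxide, because the C5'=C6' bond inherits from the ring the cis placement of C4' and C1', and because the C6' oxygen is capped as a methyl ether and cannot lactonise onto the ester. No stereocentre is created, and the E-alkene, conjugated first to an enolate and then to a ketone deactivated by two phenoxides, should resist Michael addition of surplus 3, while the cold acetic acid quench avoids closure of the 2'-hydroxychalcone to the flavanone.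

Step 2
Reactants: 5 (E)-2',4'-dihydroxy-4,6'-dimethoxychalcone; 6 3-methylbut-2-enal
Product: 8 target, via o-quinone methide 7 (not isolated)
Conditions: 6 (2 equiv), ethylenediammonium diacetate (20 mol %), toluene, 110 °C
Reagents that add atoms: none
Why: This is the known amine-salt-catalysed formal [3+3] chromene annulation of resorcinols with enals (Knoevenagel-type condensation through the iminium ion of 6, loss of water to 7, oxa-6π electrocyclisation), in which C3', flanked by two free hydroxyls and favoured by the bond fixation of the C2'–OH···O=C chelate, should be the reacting carbon and the free O4' rather than the chelated O2' should close the pyran, while the near-neutral catalyst spares the enone.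

**Compound list**

| No. | Name | SMILES | Role |
|---|---|---|---|
| 1 | yangonin, 4-methoxy-6-[(E)-2-(4-methoxyphenyl)ethenyl]-2H-pyran-2-one | COC1=CC(=O)OC(/C=C/c2ccc(OC)cc2)=C1 | starting material |
| 2 | tert-butyl acetate | CC(=O)OC(C)(C)C | starting material |
| 3 | lithium 1-tert-butoxyethen-1-olate (lithium enolate of 2) | [Li+].C=C([O-])OC(C)(C)C | intermediate |
| 4 | tert-butyl (4E,8E)-5-methoxy-9-(4-methoxyphenyl)-3,7-dioxonona-4,8-dienoate (C3 carbonyl and C6 methylene cis on the enol ether bond) | CC(C)(C)OC(=O)CC(=O)/C=C(/OC)CC(=O)/C=C/c1ccc(OC)cc1 | intermediate |
| 5 | (E)-1-(2,4-dihydroxy-6-methoxyphenyl)-3-(4-methoxyphenyl)prop-2-en-1-one (2',4'-dihydroxy-4,6'-dimethoxychalcone) | COc1ccc(/C=C/C(=O)c2c(O)cc(O)cc2OC)cc1 | intermediate |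
| 6 | 3-methylbut-2-enal | CC(C)=CC=O | starting material |
| 7 | (2Z)-3-hydroxy-5-methoxy-4-[(E)-3-(4-methoxyphenyl)prop-2-enoyl]-2-(3-methylbut-2-en-1-ylidene)cyclohexa-3,5-dien-1-one (prenylidene chain cis to the C4' carbonyl) | COc1ccc(/C=C/C(=O)C2=C(O)/C(=C/C=C(C)C)C(=O)C=C2OC)cc1 | intermediate |
| 8 | (E)-1-(5-hydroxy-7-methoxy-2,2-dimethyl-2H-chromen-6-yl)-3-(4-methoxyphenyl)prop-2-en-1-one | COc1ccc(/C=C/C(=O)c2c(OC)cc3c(c2O)C=CC(C)(C)O3)cc1 | target |

Total step count: 2. Longest linear sequence: 2.

**Steps most likely to fail** (the route has only two steps, so both are ranked and there is no third entry)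

1. Step 1, the step that bears the label.
   - **What may go wrong:**
     - The enolate may add in conjugate fashion to the pyranone, or displace the 4-methoxy group, instead of being acylated.
     - The sequence may stall after ring opening, because the ester of a lithiated β-keto ester, hindered further by the tert-butyl group, is a weak electrophile.
     - Unclosed material may then cyclise in the aldol sense on work-up.
     - Surplus enolate may add to the enone during a long warm period.
   - **Fallback (known chemistry):** ring A is bought instead of built and the order of events is inverted. The fallback sets out from 6 and rejoins the route at 8. Aldehyde 6 is condensed with purchased 1-(2,4-dihydroxy-6-methoxyphenyl)ethanone under ethylenediammonium diacetate catalysis in hot toluene, which is the established chromenylation of acylresorcinols. This gives 1-(5-hydroxy-7-methoxy-2,2-dimethyl-2H-chromen-6-yl)ethanone F1. A Claisen–Schmidt condensation of F1 with purchased 4-methoxybenzaldehyde (KOH, EtOH, room temperature) should then give 8 directly. No protecting group is needed because the only free hydroxyl is chelated.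

2. Step 2.
   - **What may go wrong:**
     - Regiocontrol between C3' and C5' may be lost.
     - The quinone methide may close on the chelated O2'.
     - Heat or amine may induce oxa-Michael isomerisation of the 2'-hydroxychalcone to the flavanone.
   - **Fallback:** the C–O bond is made first and the C–C bond follows by sigmatropic shift. The fallback sets out from 5 and returns at 8. The more acidic, unchelated 4'-hydroxyl of 5 is alkylated with 3-chloro-3-methylbut-1-yne (K2CO3, KI, acetone, reflux). This gives (E)-1-[2-hydroxy-6-methoxy-4-(2-methylbut-3-yn-2-yloxy)phenyl]-3-(4-methoxyphenyl)prop-2-en-1-one F2. Heating F2 in o-xylene at reflux should trigger the aromatic propargyl Claisen rearrangement to C3', a hydrogen shift to 7 and oxa-6π closure to 8. O4' is thus fixed as the pyran oxygen from the outset, and no nucleophilic amine is present.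

**Further compounds**
F1 | step 1 | 1-(5-hydroxy-7-methoxy-2,2-dimethyl-2H-chromen-6-yl)ethanone | CC(=O)c1c(OC)cc2c(c1O)C=CC(C)(C)O2
F2 | step 2 | (E)-1-[2-hydroxy-6-methoxy-4-(2-methylbut-3-yn-2-yloxy)phenyl]-3-(4-methoxyphenyl)prop-2-en-1-one | COc1ccc(/C=C/C(=O)c2c(O)cc(OC(C)(C)C#C)cc2OC)cc1
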